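**Strategy.** The plan cuts the side chain at C21'–C22', the sp3–sp2 bond from the homoallylic CH2 beside the C18'=C19' alkene (prenyl unit 5) to the vinylic CH of the C22'=C23' alkene (unit 6). The left half is carried as a terminal 1,3-diene (C18'=C19'–C20'=C21') with the naphthoquinone ring masked as its hydroquinone dimethyl ether; the right half is an (E)-1-iodo-2-methylalkene. In one operation, chemoselective 9-BBN hydroboration of the diene terminus and stereoretentive B-alkyl Suzuki–Miyaura coupling create the C21' methylene and the C21'–C22' bond with 22'E geometry. Both flanking methyl stereocentres come from (S)-citronellyl bromide; ceric oxidation finally unveils the quinone.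

Key step: step 14

Remark: side-chain carbons are numbered C1'–C32' from the ring. CIP analysis of the target gives 2'E,7'S,11'R,15'R,18'E,22'E,26'E; the three methyl stereocentres share one spatial sense, so C7' and C15' both come from (S)-citronellyl bromide used in the same orientation. 1,4-Dimethoxy-2-methylnaphthalene (5) is taken as a catalogue compound.

**Step 1**
Reactants: 1 (S)-citronellyl bromide
Product: 2 (2E,6S)-8-bromo-2,6-dimethyloct-2-en-1-ol
Conditions: SeO2 (cat.), t-BuOOH (70% aq.), salicylic acid (cat.), CH2Cl2, rt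
Reagents that add atoms: selenium dioxide O=[Se]=O (oxygen carrier); tert-butyl hydroperoxide CC(C)(C)OO (terminal oxidant)
Why: Sharpless catalytic SeO2 allylic oxidation (ene reaction, then [2,3]-sigmatropic shift) attacks the gem-dimethyl terminus at the methyl trans to the chain and should give the (E)-allylic alcohol without touching the stereocentre or the primary bromide; any over-oxidised enal is compound 10 and can be pooled into step 8.

**Step 2**
Reactants: 2 (2E,6S)-8-bromo-2,6-dimethyloct-2-en-1-ol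
Product: 3 (2R,6S)-8-bromo-2,6-dimethyloctan-1-ol
Conditions: H2 (30 atm), Ru(OAc)2[(R)-BINAP] (1 mol %), MeOH, rt
Reagents that add atoms: none
Why: Noyori–Takaya asymmetric hydrogenation of an allylic alcohol, in which the Ru–BINAP complex chelates hydroxyl and alkene and delivers H2 to one olefin face, so C2 is set by the catalyst (the (R)-ligand is expected to give 2R by the chelate model under which the (S)-ligand converts geraniol into (R)-citronellol; the sense is to be verified on a pilot run and the ligand antipode exchanged if needed) while C6 and the C–Br bond are untouched.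

**Step 3**
Reactants: 3 (2R,6S)-8-bromo-2,6-dimethyloctan-1-ol
Product: 4 (2R,6S)-2,6-dimethylundec-10-yn-1-ol
Conditions: 1,3-dilithiopropyne (excess; from propyne, 2 n-BuLi, TMEDA, THF/hexane, −78 → 0 °C), 3 added as its lithium alkoxide (n-BuLi, 1 equiv), −78 °C → rt; H2O
Reagents that add atoms: propyne CC#C
Why: SN2 alkylation of 1,3-dilithiopropyne at its propargylic carbon (three-carbon homologation of a primary bromide to a terminal alkyne) with the hydroxyl carried as its lithium alkoxide and both stereocentres remote from the reacting carbon.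

**Step 4**
Reactants: 5 1,4-dimethoxy-2-methylnaphthalene
Product: 6 2-(chloromethyl)-1,4-dimethoxy-3-methylnaphthalene
Conditions: (CH2O)n, conc. HCl, AcOH, rt → 50 °C
Reagents that add atoms: formaldehyde (as paraformaldehyde) C=O; hydrogen chloride Cl
Why: Blanc chloromethylation, in which the only free position of the electron-rich substituted ring is attacked by protonated formaldehyde and the benzylic alcohol is converted into the chloride in situ.

**Step 5**
Reactants: 4 (2R,6S)-2,6-dimethylundec-10-yn-1-ol; 6 2-(chloromethyl)-1,4-dimethoxy-3-methylnaphthalene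
Product: 8 (2R,6S,10E)-12-(1,4-dimethoxy-3-methylnaphthalen-2-yl)-2,6,10-trimethyldodec-10-en-1-ol, via alkenylalane 7 (not isolated)
Conditions: AlMe3 (3 equiv), Cp2ZrCl2 (0.25 equiv), ClCH2CH2Cl, 0 °C → rt; volatiles removed; then 6, NiCl2(PPh3)2/n-BuLi (3 mol % Ni(0)), THF, rt; aq. HCl
Reagents that add atoms: trimethylaluminium C[Al](C)C
Why: Negishi Zr-catalysed syn-methylalumination of the terminal alkyne (Me and Al cis, Al on the terminal carbon) sets the 2'E trisubstituted alkene, and Ni(0)-catalysed cross-coupling of the alkenylalane with the benzylic chloride proceeds with retention, the hydroxyl being masked in situ as its aluminium alkoxide.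

**Step 6**
Reactants: 8 (2R,6S,10E)-12-(1,4-dimethoxy-3-methylnaphthalen-2-yl)-2,6,10-trimethyldodec-10-en-1-ol
Product: 9 (2R,6S,10E)-12-(1,4-dimethoxy-3-methylnaphthalen-2-yl)-2,6,10-trimethyldodec-10-en-1-yl 4-methylbenzenesulfonate
Conditions: TsCl, pyridine, DMAP (cat.), CH2Cl2, 0 °C → rt
Reagents that add atoms: p-toluenesulfonyl chloride Cc1ccc(cc1)S(=O)(=O)Cl
Why: Sulfonylation of the primary alcohol gives the leaving group for the chain coupling and does not involve the C2 stereocentre.

**Step 7**
Reactants: 2 (2E,6S)-8-bromo-2,6-dimethyloct-2-en-1-ol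
Product: 10 (2E,6S)-8-bromo-2,6-dimethyloct-2-enal
Conditions: MnO2, CH2Cl2, rt
Reagents that add atoms: none
Why: Allylic alcohol oxidation with MnO2 should give the enal without E/Z isomerisation and without affecting the alkyl bromide.

**Step 8**
Reactants: 10 (2E,6S)-8-bromo-2,6-dimethyloct-2-enal
Product: 11 (3E,7S)-9-bromo-3,7-dimethylnona-1,3-diene
Conditions: Ph3PCH3Br, KHMDS, THF, 0 °C; then 10, −78 → 0 °C
Reagents that add atoms: methyltriphenylphosphonium bromide [Br-].C[P+](c1ccccc1)(c1ccccc1)c1ccccc1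
Why: Wittig methylenation of the enal gives the terminal 1,3-diene, since carbonyl addition of the ylide is far faster than its alkylation by the primary bromide and the trisubstituted alkene keeps its E geometry.

**Step 9**
Reactants: 9 (2R,6S,10E)-12-(1,4-dimethoxy-3-methylnaphthalen-2-yl)-2,6,10-trimethyldodec-10-en-1-yl 4-methylbenzenesulfonate; 11 (3E,7S)-9-bromo-3,7-dimethylnona-1,3-diene
Product: 13 2-[(2E,7S,11R,15R,18E)-3,7,11,15,19-pentamethylhenicosa-2,18,20-trien-1-yl]-1,4-dimethoxy-3-methylnaphthalene, via Grignard reagent 12 (not isolated)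
Conditions: 11, Mg, THF, rt; then added in excess to 9, Li2CuCl4 (5 mol %), THF, −78 °C → rt
Reagents that add atoms: none
Why: Kochi–Schlosser copper-catalysed sp3–sp3 coupling of a primary Grignard reagent with a primary tosylate (SN2 at CH2, so the neighbouring methyl stereocentre is untouched), to which the diene, the trisubstituted alkene and the aryl ethers are inert.

**Step 10**
Reactants: 14 1-bromo-4-methylpentane
Product: 15 6-methylhept-1-yne
Conditions: LiC≡CH·H2NCH2CH2NH2, DMSO, rt
Reagents that add atoms: lithium acetylide–ethylenediamine complex [Li]C#C.NCCN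
Why: SN2 alkylation of lithium acetylide by a primary bromide in DMSO.

**Step 11**
Reactants: 15 6-methylhept-1-yne
Product: 17 (1E)-1-iodo-2,6-dimethylhept-1-ene, via alkenylalane 16 (not isolated)
Conditions: AlMe3 (2 equiv), Cp2ZrCl2 (0.25 equiv), CH2Cl2, rt; then I2, THF, −30 → 0 °C; aq. HCl
Reagents that add atoms: trimethylaluminium C[Al](C)C; iodine II
Why: Negishi Zr-catalysed carboalumination (syn addition, Al terminal) followed by iodinolysis of the C–Al bond with retention gives the (E)-1-iodo-2-methylalkene.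

**Step 12**
Reactants: 17 (1E)-1-iodo-2,6-dimethylhept-1-ene; 18 (4-bromobut-1-yn-1-yl)trimethylsilane
Product: 21 (5E)-6,10-dimethylundec-5-en-1-yne, via organozinc bromide 19 (not isolated), via silylated enyne 20 (not isolated)
Conditions: 18, Zn dust, LiCl, THF, 50 °C; then 17, PdCl2(dppf) (3 mol %), THF, rt; then MeOH, K2CO3, rt (same flask)
Reagents that add atoms: none
Why: Negishi Pd-catalysed alkyl–alkenyl coupling of the homopropargylzinc reagent with the (E)-alkenyl iodide proceeds with retention of geometry, and methanolysis of the C(sp)–Si bond then frees the terminal alkyne.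

**Step 13**
Reactants: 21 (5E)-6,10-dimethylundec-5-en-1-yne
Product: 23 (1E,5E)-1-iodo-2,6,10-trimethylundeca-1,5-diene, via alkenylalane 22 (not isolated)
Conditions: AlMe3 (2 equiv), Cp2ZrCl2 (0.25 equiv), CH2Cl2, rt; then I2, THF, −30 → 0 °C; aq. HCl
Reagents that add atoms: trimethylaluminium C[Al](C)C; iodine II
Why: Negishi Zr-catalysed syn-carboalumination and iodinolysis with retention set the future C22'=C23' alkene as the (E)-alkenyl iodide while the existing trisubstituted alkene is inert.

**Step 14**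
Reactants: 13 2-[(2E,7S,11R,15R,18E)-3,7,11,15,19-pentamethylhenicosa-2,18,20-trien-1-yl]-1,4-dimethoxy-3-methylnaphthalene; 23 (1E,5E)-1-iodo-2,6,10-trimethylundeca-1,5-diene
Product: 25 2-[(2E,7S,11R,15R,18E,22E,26E)-3,7,11,15,19,23,27,31-octamethyldotriaconta-2,18,22,26-tetraen-1-yl]-1,4-dimethoxy-3-methylnaphthalene, via B-alkyl-9-BBN adduct 24 (not isolated)
Conditions: 9-BBN (1.2 equiv), THF, 0 °C → rt; then 23, PdCl2(dppf) (5 mol %), AsPh3, Cs2CO3, DMF/THF/H2O, rt
Reagents that add atoms: none
Why: 9-BBN adds B–H syn and anti-Markovnikov to the only monosubstituted C=C of 13 (the C20'=C21' vinyl group of the diene), putting boron on C21'; Pd(0) then inserts into the C–I bond of 23 with retention, the base-activated borate transfers its primary alkyl group, and reductive elimination forms C21'–C22'. The closest known reaction type is the B-alkyl Suzuki–Miyaura coupling of 9-BBN adducts with (E)-alkenyl iodides, including homoallylic boranes made from terminal 1,3-dienes. No ring is closed and no stereocentre is created; the 22'E geometry is carried over from 23 (syn-carboalumination) and the 18'E geometry from the SeO2 oxidation of step 1. The step needs chemoselectivity for the vinyl group over the two trisubstituted alkenes of 13 and regioselectivity for the terminal carbon, both secured by the steric demand of 9-BBN, and it needs transmetalation to outrun β-hydride elimination, which dppf/AsPh3 with Cs2CO3 in aqueous DMF favours.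

**Step 15**
Reactants: 25 2-[(2E,7S,11R,15R,18E,22E,26E)-3,7,11,15,19,23,27,31-octamethyldotriaconta-2,18,22,26-tetraen-1-yl]-1,4-dimethoxy-3-methylnaphthalene
Product: 26 2-methyl-3-[(2E,7S,11R,15R,18E,22E,26E)-3,7,11,15,19,23,27,31-octamethyldotriaconta-2,18,22,26-tetraen-1-yl]naphthalene-1,4-dione (target)
Conditions: (NH4)2Ce(NO3)6 (2.5 equiv), MeCN/CH2Cl2/H2O, 0 °C
Reagents that add atoms: water O
Why: Ce(IV) oxidative demethylation of the 1,4-dimethoxynaphthalene (arene radical cation, ipso attack of water, loss of methanol) should give the 1,4-quinone while the isolated trisubstituted alkenes and the remote stereocentres are unaffected.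

**Compound list**

1 | (S)-citronellyl bromide, (6S)-8-bromo-2,6-dimethyloct-2-ene | BrCC[C@@H](C)CCC=C(C)C | starting material
2 | (2E,6S)-8-bromo-2,6-dimethyloct-2-en-1-ol | BrCC[C@@H](C)CC/C=C(\C)CO | intermediate
3 | (2R,6S)-8-bromo-2,6-dimethyloctan-1-ol | BrCC[C@@H](C)CCC[C@@H](C)CO | intermediate
4 | (2R,6S)-2,6-dimethylundec-10-yn-1-ol | C#CCCC[C@@H](C)CCC[C@@H](C)CO | intermediate
5 | 1,4-dimethoxy-2-methylnaphthalene | COc1cc(C)c(OC)c2ccccc12 | starting material
6 | 2-(chloromethyl)-1,4-dimethoxy-3-methylnaphthalene | COc1c(C)c(CCl)c(OC)c2ccccc12 | intermediate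
7 | dimethyl[(1E,6S,10R)-11-(dimethylalumanyloxy)-2,6,10-trimethylundec-1-en-1-yl]alumane | C[Al](C)/C=C(\C)CCC[C@@H](C)CCC[C@@H](C)CO[Al](C)C | intermediate
8 | (2R,6S,10E)-12-(1,4-dimethoxy-3-methylnaphthalen-2-yl)-2,6,10-trimethyldodec-10-en-1-ol | COc1c(C)c(C/C=C(\C)CCC[C@@H](C)CCC[C@@H](C)CO)c(OC)c2ccccc12 | intermediate
9 | (2R,6S,10E)-12-(1,4-dimethoxy-3-methylnaphthalen-2-yl)-2,6,10-trimethyldodec-10-en-1-yl 4-methylbenzenesulfonate | COc1c(C)c(C/C=C(\C)CCC[C@@H](C)CCC[C@@H](C)COS(=O)(=O)c3ccc(C)cc3)c(OC)c2ccccc12 | intermediate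
10 | (2E,6S)-8-bromo-2,6-dimethyloct-2-enal | BrCC[C@@H](C)CC/C=C(\C)C=O | intermediate
11 | (3E,7S)-9-bromo-3,7-dimethylnona-1,3-diene | BrCC[C@@H](C)CC/C=C(\C)C=C | intermediate
12 | [(3S,6E)-3,7-dimethylnona-6,8-dien-1-yl]magnesium bromide | Br[Mg]CC[C@@H](C)CC/C=C(\C)C=C | intermediate
13 | 2-[(2E,7S,11R,15R,18E)-3,7,11,15,19-pentamethylhenicosa-2,18,20-trien-1-yl]-1,4-dimethoxy-3-methylnaphthalene | COc1c(C)c(C/C=C(\C)CCC[C@@H](C)CCC[C@@H](C)CCC[C@@H](C)CC/C=C(\C)C=C)c(OC)c2ccccc12 | intermediate
14 | 1-bromo-4-methylpentane | CC(C)CCCBr | starting material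
15 | 6-methylhept-1-yne | C#CCCCC(C)C | intermediate
16 | [(1E)-2,6-dimethylhept-1-en-1-yl]dimethylalumane | C[Al](C)/C=C(\C)CCCC(C)C | intermediate
17 | (1E)-1-iodo-2,6-dimethylhept-1-ene | I/C=C(\C)CCCC(C)C | intermediate
18 | (4-bromobut-1-yn-1-yl)trimethylsilane | C[Si](C)(C)C#CCCBr | starting material
19 | [4-(trimethylsilyl)but-3-yn-1-yl]zinc bromide | C[Si](C)(C)C#CCC[Zn]Br | intermediate
20 | [(5E)-6,10-dimethylundec-5-en-1-yn-1-yl]trimethylsilane | C[Si](C)(C)C#CCC/C=C(\C)CCCC(C)C | intermediate
21 | (5E)-6,10-dimethylundec-5-en-1-yne | C#CCC/C=C(\C)CCCC(C)C | intermediate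
22 | dimethyl[(1E,5E)-2,6,10-trimethylundeca-1,5-dien-1-yl]alumane | C[Al](C)/C=C(\C)CC/C=C(\C)CCCC(C)C | intermediate
23 | (1E,5E)-1-iodo-2,6,10-trimethylundeca-1,5-diene | I/C=C(\C)CC/C=C(\C)CCCC(C)C | intermediate
24 | 9-[(3E,7R,11R,15S,19E)-21-(1,4-dimethoxy-3-methylnaphthalen-2-yl)-3,7,11,15,19-pentamethylhenicosa-3,19-dien-1-yl]-9-borabicyclo[3.3.1]nonane | COc1c(C)c(C/C=C(\C)CCC[C@@H](C)CCC[C@@H](C)CCC[C@@H](C)CC/C=C(\C)CCB3C4CCCC3CCC4)c(OC)c2ccccc12 | intermediate
25 | 2-[(2E,7S,11R,15R,18E,22E,26E)-3,7,11,15,19,23,27,31-octamethyldotriaconta-2,18,22,26-tetraen-1-yl]-1,4-dimethoxy-3-methylnaphthalene | COc1c(C)c(C/C=C(\C)CCC[C@@H](C)CCC[C@@H](C)CCC[C@@H](C)CC/C=C(\C)CC/C=C(\C)CC/C=C(\C)CCCC(C)C)c(OC)c2ccccc12 | intermediate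
26 | 2-methyl-3-[(2E,7S,11R,15R,18E,22E,26E)-3,7,11,15,19,23,27,31-octamethyldotriaconta-2,18,22,26-tetraen-1-yl]naphthalene-1,4-dione | CC1=C(C/C=C(\C)CCC[C@@H](C)CCC[C@@H](C)CCC[C@@H](C)CC/C=C(\C)CC/C=C(\C)CC/C=C(\C)CCCC(C)C)C(=O)c2ccccc2C1=O | target

**Totals.** Total step count: 15. Longest linear sequence: 8 steps (steps 1, 2, 3, 5, 6, 9, 14, 15, from compound 1 to 26).

**Steps most likely to fail**

Step 14. The homoallylic borane may transmetalate slowly, so that β-hydride elimination or protodeboronation competes with coupling, and hydroboration may spill over onto the trisubstituted alkenes. The fallback sets out from 13 and comes back at 25. It isolates the C21' nucleophile precursor and uses zinc instead of boron. Hydroboration of 13 with 9-BBN followed by NaOH/H2O2 gives (3E,7R,11R,15S,19E)-21-(1,4-dimethoxy-3-methylnaphthalen-2-yl)-3,7,11,15,19-pentamethylhenicosa-3,19-dien-1-ol F1. Iodination (I2, PPh3, imidazole, CH2Cl2) gives 2-[(2E,7S,11R,15R,18E)-21-iodo-3,7,11,15,19-pentamethylhenicosa-2,18-dien-1-yl]-1,4-dimethoxy-3-methylnaphthalene F2. Zinc insertion (Zn dust, LiCl, THF) gives [(3E,7R,11R,15S,19E)-21-(1,4-dimethoxy-3-methylnaphthalen-2-yl)-3,7,11,15,19-pentamethylhenicosa-3,19-dien-1-yl]zinc iodide F3, which is coupled with 23 under Negishi conditions (PdCl2(dppf), THF, rt) to give 25.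

Step 2. Facial discrimination of the α-methyl allylic alcohol by the Ru–BINAP chelate may be insufficient or of the unexpected sense, and alkene migration may erode it further. The fallback sets out from 10 and comes back at 3. It moves the stereo-defining reduction onto the carboxylic acid, the substrate class of tiglic acid. Pinnick oxidation of 10 (NaClO2, NaH2PO4, 2-methyl-2-butene, t-BuOH/H2O) gives (2E,6S)-8-bromo-2,6-dimethyloct-2-enoic acid F4. Carboxylate-directed hydrogenation with Ru(OAc)2(H8-BINAP), using the ligand antipode that converts tiglic acid into (R)-2-methylbutanoic acid, should give (2R,6S)-8-bromo-2,6-dimethyloctanoic acid F5. Reduction with BH3·THF gives 3.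

Step 5. Methyl transfer from aluminium to the benzylic electrophile, regioisomeric carbometalation and protodealumination by the alkoxide may compete with the one-flask alkenyl transfer. The fallback sets out from 4 and 6 and comes back at 8. It reverses the polarity of the coupling. Carboalumination of 4 (AlMe3, Cp2ZrCl2) followed by I2 gives (2R,6S,10E)-11-iodo-2,6,10-trimethylundec-10-en-1-ol F6. Zinc insertion into 6 (Zn dust, LiCl, THF) gives [(1,4-dimethoxy-3-methylnaphthalen-2-yl)methyl]zinc chloride F7. Negishi coupling of F6 with F7 (Pd(OAc)2/SPhos, THF, rt, conditions that tolerate a free hydroxyl) gives 8.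

**Further compounds**

F1 | step 14 | (3E,7R,11R,15S,19E)-21-(1,4-dimethoxy-3-methylnaphthalen-2-yl)-3,7,11,15,19-pentamethylhenicosa-3,19-dien-1-ol | COc1c(C)c(C/C=C(\C)CCC[C@@H](C)CCC[C@@H](C)CCC[C@@H](C)CC/C=C(\C)CCO)c(OC)c2ccccc12
F2 | step 14 | 2-[(2E,7S,11R,15R,18E)-21-iodo-3,7,11,15,19-pentamethylhenicosa-2,18-dien-1-yl]-1,4-dimethoxy-3-methylnaphthalene | COc1c(C)c(C/C=C(\C)CCC[C@@H](C)CCC[C@@H](C)CCC[C@@H](C)CC/C=C(\C)CCI)c(OC)c2ccccc12
F3 | step 14 | [(3E,7R,11R,15S,19E)-21-(1,4-dimethoxy-3-methylnaphthalen-2-yl)-3,7,11,15,19-pentamethylhenicosa-3,19-dien-1-yl]zinc iodide | COc1c(C)c(C/C=C(\C)CCC[C@@H](C)CCC[C@@H](C)CCC[C@@H](C)CC/C=C(\C)CC[Zn]I)c(OC)c2ccccc12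
F4 | step 2 | (2E,6S)-8-bromo-2,6-dimethyloct-2-enoic acid | BrCC[C@@H](C)CC/C=C(\C)C(=O)O
F5 | step 2 | (2R,6S)-8-bromo-2,6-dimethyloctanoic acid | BrCC[C@@H](C)CCC[C@@H](C)C(=O)O
F6 | step 5 | (2R,6S,10E)-11-iodo-2,6,10-trimethylundec-10-en-1-ol | I/C=C(\C)CCC[C@@H](C)CCC[C@@H](C)CO
F7 | step 5 | [(1,4-dimethoxy-3-methylnaphthalen-2-yl)methyl]zinc chloride | COc1c(C)c(C[Zn]Cl)c(OC)c2ccccc12
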